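**Retrosynthetic overview**

- Ring A (the arene) is bought intact as 2-hydroxy-6-iodobenzoic acid. Ring B (the lactone) is the only ring made, and it is closed last.
- Ring B is closed by an enantioselective palladium-catalysed arylation/lactonisation of an acyclic (3E,5E)-triene, which forms C4–C4a and C3–O together and sets C3.
- The triene comes from (2E,4E)-octadeca-2,4-dienal by Wittig methylenation.
- The dienal is not made by olefination. Its C1–C5 (C3 and the whole E,E-diene of the target) are the five ring carbons of pyridine, released by dearomatising ring-opening to the glutaconaldehyde enolate, to which the C13 chain is added as a Grignard reagent.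

Assumption: 2-hydroxy-6-iodobenzoic acid is bought as a catalogue compound, and the antipode of ligand PA (N,N-bis(1-phenylethyl)dinaphtho[2,1-d:1',2'-f][1,3,2]dioxaphosphepin-4-amine, the diastereomer with like descriptors at the axis and both stereocentres) that gives the (R)-lactone is fixed in a first test run.

**Route**

Step 1
Reactants: 1 pyridine
Product: 4 potassium (1E,3E)-5-oxopenta-1,3-dien-1-olate (glutaconaldehyde potassium salt), via pyridinium-1-sulfonate 2 (not isolated), via ring-opened sulfamate 3 (not isolated)
Conditions: ClSO3H (0.5 equiv), CHCl3, 0 °C; then KOH (4 equiv), H2O, −20 → 40 °C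
Reagents that add atoms: potassium hydroxide, [K+].[OH-]
Why: Zincke-type dearomatising ring-opening, in which N-sulfonation makes C2 of pyridine electrophilic, hydroxide adds there, the 1,2-dihydropyridine opens by 6π-electrocyclic ring-opening and the N-sulfonyl imine is hydrolysed, so the five ring carbons emerge as the all-trans glutaconaldehyde enolate (no stereocentre formed).

Step 2
Reactants: 4 glutaconaldehyde potassium salt; 5 1-bromotridecane
Product: 8 (2E,4E)-octadeca-2,4-dienal, via tridecylmagnesium bromide 6 (not isolated), via dienolate adduct 7 (not isolated)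
Conditions: 5, Mg, THF, 40 °C; then 4, THF, 0 °C → rt; then 2 M HCl, 0 °C → rt
Reagents that add atoms: none
Why: Grignard 1,2-addition to the formyl carbon of the vinylogous formate anion stops at mono-addition because the adduct is an unreactive dienolate, and acidification triggers vinylogous E1cB loss of water to the thermodynamically preferred (2E,4E)-dienal, so both olefin geometries are fixed without any olefination (the transient carbinol centre is destroyed).

Step 3
Reactants: 8 (2E,4E)-octadeca-2,4-dienal
Product: 9 (3E,5E)-nonadeca-1,3,5-triene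
Conditions: Ph3PCH3Br (1.3 equiv), KOtBu (1.25 equiv), THF, 0 °C → rt
Reagents that add atoms: methyltriphenylphosphonium bromide, C[P+](c1ccccc1)(c1ccccc1)c1ccccc1.[Br-]
Why: Wittig methylenation with the non-stabilised ylide converts the formyl group into the terminal vinyl group without touching the E,E-diene (no stereocentre formed).

Step 4
Reactants: 9 (3E,5E)-nonadeca-1,3,5-triene; 10 2-hydroxy-6-iodobenzoic acid
Product: 11 (3R)-3-[(1E,3E)-heptadeca-1,3-dien-1-yl]-8-hydroxy-3,4-dihydro-1H-isochromen-1-one
Conditions: Pd2(dba)3 (2.5 mol %), PA (11 mol %, whichever enantiomer gives 11), Ag2CO3 (1.0 equiv), 10 (1.3 equiv), 1,4-dioxane, 50 °C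
Reagents that add atoms: none
Why: Proposed new method: oxidative addition of zerovalent palladium into the carbon–iodine bond of 10, regioselective syn-carbopalladation of the only monosubstituted alkene of 9 with the aryl group going to CH2, and anti attack of the ortho-carboxylate on the proximal terminus of the resulting syn-η3-pentadienylpalladium unit (six-membered ring favoured over eight or ten, conjugated E,E-diene kept) close ring B, with the chiral phosphoramidite–palladium fragment selecting the allyl face that leads to (R)-configured C3; the closest known reaction type is the Larock heteroannulation of 1,3-dienes with ortho-iodobenzoic acids and related aryl iodides, including enantioselective phosphoramidite–palladium versions with ortho-iodoanilines and ortho-iodophenols, whereas a conjugated triene and an enantioselective carboxylate closure are untested.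

**Compound list**

1 | pyridine | c1ccncc1 | starting material
2 | pyridinium-1-sulfonate (pyridine–sulfur trioxide adduct) | [O-]S(=O)(=O)[n+]1ccccc1 | intermediate
3 | potassium N-[(1E,3E)-5-oxopenta-1,3-dien-1-yl]sulfamate (ring-opened sulfamate, drawn as the amino-dienal tautomer) | [K+].[O-]S(=O)(=O)N/C=C/C=C/C=O | intermediate
4 | potassium (1E,3E)-5-oxopenta-1,3-dien-1-olate (glutaconaldehyde potassium salt) | [K+].[O-]/C=C/C=C/C=O | intermediate
5 | 1-bromotridecane | CCCCCCCCCCCCCBr | starting material
6 | tridecylmagnesium bromide | CCCCCCCCCCCCC[Mg]Br | intermediate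
7 | bromomagnesium potassium (1E,3E)-5-oxidooctadeca-1,3-dien-1-olate (dienolate adduct, racemic at C5) | CCCCCCCCCCCCCC([O-])/C=C/C=C/[O-].[K+].[Mg+2].[Br-] | intermediate
8 | (2E,4E)-octadeca-2,4-dienal | CCCCCCCCCCCCC/C=C/C=C/C=O | intermediate
9 | (3E,5E)-nonadeca-1,3,5-triene | CCCCCCCCCCCCC/C=C/C=C/C=C | intermediate
10 | 2-hydroxy-6-iodobenzoic acid | OC(=O)c1c(O)cccc1I | starting material
11 | (3R)-3-[(1E,3E)-heptadeca-1,3-dien-1-yl]-8-hydroxy-3,4-dihydro-1H-isochromen-1-one | CCCCCCCCCCCCC/C=C/C=C/[C@H]1Cc2cccc(O)c2C(=O)O1 | target

**Step count**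

Total step count: 4. Longest linear sequence: 4 steps (1 → 4 → 8 → 9 → 11).

**Steps most likely to fail, with fallbacks**

Step 4 is the most likely to fail. The enantioselectivity is unproven for a carboxylate closing onto a pentadienylpalladium unit. Heck-type β-hydride elimination to an aryl tetraene can compete. Zerovalent palladium can also re-ionise the dienylic lactone and erode the ee, which is why 10 is kept in excess and the reaction is stopped once 9 is consumed.

The fallback sets out from dienal 8 and comes back at 11. Commercial 2,2,5-trimethyl-4H-1,3-benzodioxin-4-one is deprotonated at its benzylic methyl group with LiN(iPr)2 in THF at −78 °C to give 5-(lithiomethyl)-2,2-dimethyl-4H-1,3-benzodioxin-4-one F1. This adds 1,2 to 8 to give the lithium alkoxide, lithium (3E,5E)-1-(2,2-dimethyl-4-oxo-4H-1,3-benzodioxin-5-yl)nonadeca-3,5-dien-2-olate F2. On warming to 0 °C the alkoxide closes onto the dioxinone carbonyl, expels acetone and frees the phenol, giving the racemic lactone (3RS)-3-[(1E,3E)-heptadeca-1,3-dien-1-yl]-8-hydroxy-3,4-dihydro-1H-isochromen-1-one F3. Preparative chromatography on a chiral stationary phase then separates 11 from its (3S)-enantiomer, (3S)-3-[(1E,3E)-heptadeca-1,3-dien-1-yl]-8-hydroxy-3,4-dihydro-1H-isochromen-1-one F4. This forms C3–C4 instead of C4–C4a and takes the enantiopurity from a resolution instead of from catalysis.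

Step 2 is the second risk. Salt 4 is a poorly soluble, deactivated vinylogous carboxylate, so the Grignard addition can be slow or incomplete, and the acid-induced elimination must be driven fully to the E,E-isomer.

The fallback sets out from 4 and comes back at 8. Ph3PBr2 in CH2Cl2 at 0 °C converts the enolate oxygen of 4 into a vinyl bromide, giving (2E,4E)-5-bromopenta-2,4-dienal F5. Negishi coupling of this with tridecylzinc bromide F6 (made from 5 with Zn dust and LiCl in THF) under Pd(PPh3)4 in THF at rt puts the C13 chain on the former enolate carbon and gives 8 directly. The chain is thus attached by sp2–sp3 cross-coupling instead of carbonyl addition and elimination.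

Step 1 is the third risk. The ring-opening is exothermic and temperature-sensitive, the yield is moderate, and the hygroscopic, air-sensitive salt decides the quality of step 2.

The fallback sets out from 1 and comes back at 8. Pyridine is N-arylated with 1-chloro-2,4-dinitrobenzene in refluxing acetone to give 1-(2,4-dinitrophenyl)pyridinium chloride F7. Dimethylamine in EtOH at 0 °C opens the ring to the vinamidinium salt N-[(2E,4E)-5-(dimethylamino)penta-2,4-dien-1-ylidene]-N-methylmethanaminium chloride F8 with loss of 2,4-dinitroaniline. Aqueous NaOH hydrolyses this to the Zincke aldehyde (2E,4E)-5-(dimethylamino)penta-2,4-dienal F9. Grignard reagent 6 adds to its formyl group in THF at −78 → 0 °C to give bromomagnesium (1E,3E)-1-(dimethylamino)octadeca-1,3-dien-5-olate F10. Aqueous HCl then expels dimethylamine and water in a vinylogous Bouveault-type aldehyde synthesis and delivers 8.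

**Further compounds**

F1 | step 4 | 5-(lithiomethyl)-2,2-dimethyl-4H-1,3-benzodioxin-4-one | [Li]Cc1cccc2c1C(=O)OC(C)(C)O2
F2 | step 4 | lithium (3E,5E)-1-(2,2-dimethyl-4-oxo-4H-1,3-benzodioxin-5-yl)nonadeca-3,5-dien-2-olate (racemic) | CCCCCCCCCCCCC/C=C/C=C/C([O-])Cc1cccc2c1C(=O)OC(C)(C)O2.[Li+]
F3 | step 4 | (3RS)-3-[(1E,3E)-heptadeca-1,3-dien-1-yl]-8-hydroxy-3,4-dihydro-1H-isochromen-1-one (racemate) | CCCCCCCCCCCCC/C=C/C=C/C1Cc2cccc(O)c2C(=O)O1
F4 | step 4 | (3S)-3-[(1E,3E)-heptadeca-1,3-dien-1-yl]-8-hydroxy-3,4-dihydro-1H-isochromen-1-one | CCCCCCCCCCCCC/C=C/C=C/[C@@H]1Cc2cccc(O)c2C(=O)O1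
F5 | step 2 | (2E,4E)-5-bromopenta-2,4-dienal | Br/C=C/C=C/C=O
F6 | step 2 | tridecylzinc bromide | CCCCCCCCCCCCC[Zn]Br
F7 | step 1 | 1-(2,4-dinitrophenyl)pyridinium chloride | [Cl-].[O-][N+](=O)c1ccc(c(c1)[N+](=O)[O-])[n+]1ccccc1
F8 | step 1 | N-[(2E,4E)-5-(dimethylamino)penta-2,4-dien-1-ylidene]-N-methylmethanaminium chloride | C[N+](C)=C/C=C/C=C/N(C)C.[Cl-]
F9 | step 1 | (2E,4E)-5-(dimethylamino)penta-2,4-dienal | CN(C)/C=C/C=C/C=O
F10 | step 1 | bromomagnesium (1E,3E)-1-(dimethylamino)octadeca-1,3-dien-5-olate (racemic) | CCCCCCCCCCCCCC([O-])/C=C/C=C/N(C)C.[Mg+2].[Br-]
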